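The numbers are invented; what happens was integrated by code.

The flask runs two cycles in series. From flask to flask the loading of free catalyst changes and the rest of the charge stays.

the same everywhere: substrate 0.10 M; reagent 1.50 equiv; second catalyst 1.6 mol%; time 2.0 min

| run | free catalyst |
|---|---|
| epsilon | 0.12 mol% |
| zeta | 0.25 mol% |
| eta | 0.5 mol% |
| theta | 1 mol% |
| beta | 2 mol% |

    substrate + free catalyst → free catalyst + open intermediate (k1 = 12 L mol⁻¹ s⁻¹)
    second catalyst + open intermediate ⇌ catalyst intermediate (K2 = 370 L mol⁻¹, k2 = 230 L mol⁻¹ s⁻¹)
    reagent + catalyst intermediate → second catalyst + target (k3 = 32 L mol⁻¹ s⁻¹)
    substrate → decomposition product (k4 = 6.1 × 10⁻⁶ s⁻¹)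
    2 reagent → self-condensation product (k5 = 0.057 L mol⁻¹ s⁻¹)

1. amount of target at the end, in percent of the substrate charged for epsilon, zeta, eta, theta, beta, in this order
2. how the row runs (falls all the way / hardly changes / rises, then falls / falls, then rises / rises all the way)

- a doubled species enters its step squared and goes two at a time
- "hardly changes" means that all values lie within two and a half points (for a concentration: within two and a half percent of the largest)
- run time (epsilon): 2.0 min

Opening comes first. Free catalyst returns at each turn of its step, so c(free catalyst) stays at its charge and substrate falls pseudo-first-order. In epsilon, decomposition is far slower than opening. In epsilon the opening exponent, the opening constant times c(free catalyst) times the run time, is 0.173. The substrate left is the exponential of its negative, and the part opened is 15.9%. In beta the exponent is 2.88, and the part opened is 94.4%.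

The second cycle must keep pace. At the start of beta, with second catalyst fully bound, it could turn 3.20 times as fast as substrate opens. But reagent condenses with itself, with a first half-life of 0.975 min. Reckoned for that step by itself, reagent stands at 0.0491 M at the end.

Steady flow through both intermediates holds back the opening rate times a passage time. That time is the forward binding time on charged second catalyst, 2.72 s, plus the reagent turnover time, 0.636 s, stretched by one plus the reciprocal of 0.59. It comes to 4.43 s. Opened part minus hold-up gives the row: 15.3%, 29.3%, 50.0%, 75.0%, 93.8%. By this reckoning the shape is: rises all the way.

The weak link is the reagent figure, which ignored target. In beta the substrate opened exceeds that figure. Taking target off first leaves 0.0316 M at the end, a high figure, since early self-condensation sees more reagent than this reduced charge. Fully bound second catalyst keeps pace with the final opening in beta at 0.002631 M of reagent, which lies lower. The rise stands, though the high end of the row may sit lower.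

The forecast gives 15.3%, 29%, 49%, 72.5% and 91.5%, rises all the way, below this reckoning at the high end, and says of the reagent that “by rough estimate it does not quite run out”.

The simulation gives 15.3%, 29.0%, 49.2%, 72.9% and 91.7%, rises all the way.

In epsilon at the asked time, open intermediate is made 1.01 times as fast as it is used up, each step taken net, and the substrate left, 84%, stands beside 84.1% from the opening exponent. In beta the exponent gives 5.61% of substrate left, the flask holds 5.6%, and its reagent, 5.9% of its charge, stands at 3.39 times the keep-pace level.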